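**Plan**

1. The chain is numbered C1 (alkyne CH) to C15 (CH3), with the ring oxygen between C7 and C12. The retrosynthesis cuts, in order: the acetate, C3=C4 (enyne olefination), C13–Br, C13–C14, the ring bond C11–C12, O–C12, C8–C9 and C4–C5.
2. The feature that allows the key step lies in the seven-membered oxepene. C11 is the allylic CH2 next to the cis C9=C10 bond. C12 carries the ring oxygen and adjoins C13. With C13 raised to an amide carbonyl, C12 becomes an enolate carbon and C11–C12 an internal allylation bond.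
3. In the forward direction, a C2-symmetric diepoxide (C5–C8) is opened first by a C4 hydroxymethyl synthon and then by the C9–C11 acetylide. O6 and O7 are thereby released one after the other and can be treated differently. O7 is then etherified with the C12–C13 acetamide.
4. The only ring closes in step 11. The C13–C15 arm is finished next (ethyl ketone, alcohol, bromide), followed by the C1–C4 enyne arm and the acetate.
5. C6 and C7 come unchanged from the L-tartaric acid pool. C12 is set from C7 in the closure (2,7-cis). C13 is set by Felkin–Anh reduction and then SN2 inversion. C9=C10 comes from Lindlar reduction and C3=C4 from a Peterson olefination with bulky silyl groups.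

Key step: step 11

Remark: the ring olefin carries no geometry in the target SMILES and is taken as cis, the only arrangement a seven-membered ring accepts.

**Step 1**
Reactants: 1 [(4S,5S)-2,2-dimethyl-1,3-dioxolane-4,5-diyl]bis(methylene) bis(4-methylbenzenesulfonate) (commercial 1,4-di-O-tosyl-2,3-O-isopropylidene-L-threitol)
Product: 2 (2S,3S)-2,3-dihydroxybutane-1,4-diyl bis(4-methylbenzenesulfonate)
Conditions: TsOH·H2O (cat.), EtOH/H2O 95:5, reflux
Reagents that add atoms: none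
Why: Acid-catalysed acetal hydrolysis frees the diol while the primary tosylates and both carbinol C–O bonds stay intact, so the (S,S) configuration inherited from L-tartaric acid (later C6 and C7) is untouched.

**Step 2**
Reactants: 2 (2S,3S)-2,3-dihydroxybutane-1,4-diyl bis(4-methylbenzenesulfonate)
Product: 3 (2S,2'S)-2,2'-bioxirane [(S,S)-1,2:3,4-diepoxybutane]
Conditions: KOH, Et2O/H2O, rt
Reagents that add atoms: none
Why: A double intramolecular Williamson reaction (3-exo-tet) displaces the two primary tosylates, and the stereocentres only carry the attacking oxygens and therefore keep their configuration.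

**Step 3**
Reactants: 3 (2S,2'S)-2,2'-bioxirane; 4 (chloromethyl)dimethyl(propan-2-yloxy)silane
Product: 6 (1S)-3-[dimethyl(propan-2-yloxy)silyl]-1-[(2S)-oxiran-2-yl]propan-1-ol, via silylmethyl Grignard reagent 5 (not isolated)
Conditions: 4, Mg, THF, rt; then CuI (10 mol %), 3 (2 equiv), THF, −30 °C; aq NH4Cl
Reagents that add atoms: none
Why: Copper-catalysed Grignard opening of a terminal epoxide at its CH2 terminus forms C4–C5 with a silicon-masked hydroxymethyl anion; the two epoxides of C2-symmetric 3 are homotopic, so mono-opening gives one product, and the excess of 3 holds back a second addition.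

**Step 4**
Reactants: 6 (1S)-3-[dimethyl(propan-2-yloxy)silyl]-1-[(2S)-oxiran-2-yl]propan-1-ol
Product: 7 (1S)-1-[(2S)-oxiran-2-yl]propane-1,3-diol
Conditions: H2O2 (30 %), KF, KHCO3, THF/MeOH, rt
Reagents that add atoms: hydrogen peroxide, OO
Why: Tamao–Kumada oxidation exchanges the C4–Si bond for C4–OH under bicarbonate-buffered conditions that a terminal epoxide should tolerate.

**Step 5**
Reactants: 7 (1S)-1-[(2S)-oxiran-2-yl]propane-1,3-diol
Product: 8 (4S)-2,2-dimethyl-4-[(2S)-oxiran-2-yl]-1,3-dioxane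
Conditions: 2-methoxypropene, PPTS (cat.), CH2Cl2, 0 °C
Reagents that add atoms: 2-methoxypropene, C=C(C)OC
Why: Acid-catalysed acetalisation closes the six-membered acetonide of the 1,3-diol with an acid too weak to activate the epoxide, and it puts on O6 a group that, unlike a silyl ether, cannot migrate to the adjacent C7 alkoxide of step 7.

**Step 6**
Reactants: 8 (4S)-2,2-dimethyl-4-[(2S)-oxiran-2-yl]-1,3-dioxane; 9 tert-butyldimethyl(prop-2-yn-1-yloxy)silane
Product: 11 (1S)-5-[(tert-butyldimethylsilyl)oxy]-1-[(4S)-2,2-dimethyl-1,3-dioxan-4-yl]pent-3-yn-1-ol, via lithium acetylide 10 (not isolated)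
Conditions: 9, n-BuLi, THF, −78 °C; BF3·OEt2; then 8, −78 °C
Reagents that add atoms: none
Why: Yamaguchi–Hirao alkynylation (lithium acetylide/BF3) attacks the unsubstituted epoxide carbon C8, forms C8–C9 and releases the C7 hydroxyl as the only free alcohol without touching the C7–O bond.

**Step 7**
Reactants: 11 (1S)-5-[(tert-butyldimethylsilyl)oxy]-1-[(4S)-2,2-dimethyl-1,3-dioxan-4-yl]pent-3-yn-1-ol; 12 2-chloro-N,N-dimethylacetamide
Product: 14 2-{[(1S)-5-[(tert-butyldimethylsilyl)oxy]-1-[(4S)-2,2-dimethyl-1,3-dioxan-4-yl]pent-3-yn-1-yl]oxy}-N,N-dimethylacetamide, via sodium alkoxide 13 (not isolated)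
Conditions: NaH, THF/DMF, 0 °C; 12, Bu4NI (cat.), 0 °C → rt
Reagents that add atoms: none
Why: Williamson etherification of the secondary alkoxide with the reactive α-chloroamide (iodide catalysis) forms the O–C12 bond, and the acetonide and the remote propargylic silyl ether are inert to NaH.

**Step 8**
Reactants: 14 2-{[(1S)-5-[(tert-butyldimethylsilyl)oxy]-1-[(4S)-2,2-dimethyl-1,3-dioxan-4-yl]pent-3-yn-1-yl]oxy}-N,N-dimethylacetamide
Product: 15 2-{[(1S)-1-[(4S)-2,2-dimethyl-1,3-dioxan-4-yl]-5-hydroxypent-3-yn-1-yl]oxy}-N,N-dimethylacetamide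
Conditions: TBAF, THF, 0 °C
Reagents that add atoms: none
Why: Fluoride-mediated desilylation cleaves the only silyl ether and leaves the acetonide, amide and alkyne unchanged.

**Step 9**
Reactants: 15 2-{[(1S)-1-[(4S)-2,2-dimethyl-1,3-dioxan-4-yl]-5-hydroxypent-3-yn-1-yl]oxy}-N,N-dimethylacetamide
Product: 16 2-{[(1S,3Z)-1-[(4S)-2,2-dimethyl-1,3-dioxan-4-yl]-5-hydroxypent-3-en-1-yl]oxy}-N,N-dimethylacetamide
Conditions: H2 (1 atm), Lindlar catalyst, quinoline, EtOAc, rt
Reagents that add atoms: none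
Why: Lindlar semihydrogenation delivers hydrogen syn to the alkyne and, with quinoline, should stop at the Z olefin C9=C10.

**Step 10**
Reactants: 16 2-{[(1S,3Z)-1-[(4S)-2,2-dimethyl-1,3-dioxan-4-yl]-5-hydroxypent-3-en-1-yl]oxy}-N,N-dimethylacetamide
Product: 18 2-{[(1S,3Z)-5-chloro-1-[(4S)-2,2-dimethyl-1,3-dioxan-4-yl]pent-3-en-1-yl]oxy}-N,N-dimethylacetamide, via allylic mesylate 17 (not isolated)
Conditions: MsCl, LiCl, 2,4,6-collidine, DMF, 0 °C
Reagents that add atoms: lithium chloride, [Li+].[Cl-]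
Why: Collington–Meyers chlorination (mesylation, then SN2 by chloride in the same flask) converts the primary allylic alcohol into the chloride without allylic transposition or Z-to-E isomerisation.

**Step 11**
Reactants: 18 2-{[(1S,3Z)-5-chloro-1-[(4S)-2,2-dimethyl-1,3-dioxan-4-yl]pent-3-en-1-yl]oxy}-N,N-dimethylacetamide
Product: 20 (2R,7S)-7-[(4S)-2,2-dimethyl-1,3-dioxan-4-yl]-N,N-dimethyl-2,3,6,7-tetrahydrooxepine-2-carboxamide, via potassium Z-enolate 19 (not isolated)
Conditions: KHMDS (1.1 equiv), THF (0.01 M), −78 °C → rt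
Reagents that add atoms: none
Why: KHMDS removes a C12 proton of 18 to give the Z(O) amide enolate 19, whose carbon displaces chloride from the allylic CH2 (C11) in an SN2 reaction that forms C11–C12. The closest known reaction type is the intramolecular amide-enolate alkylation of α-alkoxy-N,N-dimethylacetamides with Z-allylic chlorides, established for 2,7-cis-oxepenes and the homologous oxocenes. The oxepene closes in the 7-exo-tet mode, and the cis C9=C10 bond removes rotational freedom and folds C11 back towards the enolate carbon. C12 is controlled by C7: in the chair-like transition state the dioxanyl group at C7 stays pseudo-equatorial and the bulky C(O−)NMe2 terminus points outward, so H12 and H7 end on the same ring face (2,7-cis, 12R). The step needs C- over O-alkylation, SN2 at C11 over SN2′ at C9, and cyclisation over oligomerisation or elimination. The strongly nucleophilic amide enolate, which has no β-leaving group of its own, the unhindered primary chloride on a Z olefin and high dilution should secure these.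

**Step 12**
Reactants: 20 (2R,7S)-7-[(4S)-2,2-dimethyl-1,3-dioxan-4-yl]-N,N-dimethyl-2,3,6,7-tetrahydrooxepine-2-carboxamide
Product: 22 1-[(2R,7S)-7-[(4S)-2,2-dimethyl-1,3-dioxan-4-yl]-2,3,6,7-tetrahydrooxepin-2-yl]propan-1-one, via magnesium hemiaminal 21 (not isolated)
Conditions: EtMgBr, THF, 0 °C; aq NH4Cl
Reagents that add atoms: ethylmagnesium bromide, CC[Mg]Br
Why: Grignard addition to the tertiary amide stops at the hemiaminal 21, which is held by chelation to the ring oxygen and collapses to the ketone only on work-up, so C13–C14 forms without over-addition and without epimerising C12.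

**Step 13**
Reactants: 22 1-[(2R,7S)-7-[(4S)-2,2-dimethyl-1,3-dioxan-4-yl]-2,3,6,7-tetrahydrooxepin-2-yl]propan-1-one
Product: 23 (1R)-1-[(2R,7S)-7-[(4S)-2,2-dimethyl-1,3-dioxan-4-yl]-2,3,6,7-tetrahydrooxepin-2-yl]propan-1-ol
Conditions: L-Selectride, THF, −78 °C; aq NH4Cl
Reagents that add atoms: none
Why: In this Felkin–Anh-controlled reduction the bulky borohydride attacks anti to the C12–O bond on the side of the C12 hydrogen, which should give the syn 12,13-alkoxy alcohol, that is 13R.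

**Step 14**
Reactants: 23 (1R)-1-[(2R,7S)-7-[(4S)-2,2-dimethyl-1,3-dioxan-4-yl]-2,3,6,7-tetrahydrooxepin-2-yl]propan-1-ol
Product: 24 (4S)-4-[(2S,7R)-7-[(1S)-1-bromopropyl]-2,3,6,7-tetrahydrooxepin-2-yl]-2,2-dimethyl-1,3-dioxane
Conditions: CBr4, P(n-Oct)3, toluene, 70 °C
Reagents that add atoms: carbon tetrabromide, BrC(Br)(Br)Br
Why: Appel-type bromination through the alkoxyphosphonium salt proceeds by SN2 and inverts C13 from R to the S bromide of the target, and the neutral medium spares the acetonide and the olefin.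

**Step 15**
Reactants: 24 (4S)-4-[(2S,7R)-7-[(1S)-1-bromopropyl]-2,3,6,7-tetrahydrooxepin-2-yl]-2,2-dimethyl-1,3-dioxane
Product: 25 (1S)-1-[(2S,7R)-7-[(1S)-1-bromopropyl]-2,3,6,7-tetrahydrooxepin-2-yl]propane-1,3-diol
Conditions: AcOH/THF/H2O 3:1:1, 40 °C
Reagents that add atoms: none
Why: Mild aqueous acid hydrolyses the acetonide (acetal hydrolysis) and does not affect the secondary bromide, the ring ether or the olefin.

**Step 16**
Reactants: 25 (1S)-1-[(2S,7R)-7-[(1S)-1-bromopropyl]-2,3,6,7-tetrahydrooxepin-2-yl]propane-1,3-diol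
Product: 26 (2S,7R)-2-[(1S)-1,3-bis(triethylsilyloxy)propyl]-7-[(1S)-1-bromopropyl]-2,3,6,7-tetrahydrooxepine
Conditions: TESCl, imidazole, CH2Cl2, 0 °C → rt
Reagents that add atoms: chlorotriethylsilane, CC[Si](Cl)(CC)CC
Why: Imidazole-promoted silylation caps both hydroxyls in one operation and prepares the primary/secondary differentiation of the next step.

**Step 17**
Reactants: 26 (2S,7R)-2-[(1S)-1,3-bis(triethylsilyloxy)propyl]-7-[(1S)-1-bromopropyl]-2,3,6,7-tetrahydrooxepine
Product: 27 (3S)-3-[(2S,7R)-7-[(1S)-1-bromopropyl]-2,3,6,7-tetrahydrooxepin-2-yl]-3-[(triethylsilyl)oxy]propanal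
Conditions: (COCl)2, DMSO, CH2Cl2, −78 → −40 °C; Et3N, −78 → 0 °C
Reagents that add atoms: none
Why: Under Swern conditions a primary triethylsilyl ether is cleaved by the chlorosulfonium salt and oxidised directly to the aldehyde, whereas the hindered secondary TES ether at C6 should survive.

**Step 18**
Reactants: 28 tri(propan-2-yl)(prop-1-yn-1-yl)silane
Product: 30 1,3-bis(triisopropylsilyl)prop-1-yne, via propargyllithium 29 (not isolated)
Conditions: n-BuLi, THF, −20 °C; TIPSOTf, −78 °C → rt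
Reagents that add atoms: triisopropylsilyl trifluoromethanesulfonate, CC(C)[Si](OS(=O)(=O)C(F)(F)F)(C(C)C)C(C)C
Why: Propargylic lithiation followed by C-silylation at the CH2 terminus gives the bis-silylated Peterson reagent.

**Step 19**
Reactants: 27 (3S)-3-[(2S,7R)-7-[(1S)-1-bromopropyl]-2,3,6,7-tetrahydrooxepin-2-yl]-3-[(triethylsilyl)oxy]propanal; 30 1,3-bis(triisopropylsilyl)prop-1-yne
Product: 32 {(3Z,6S)-6-[(2S,7R)-7-[(1S)-1-bromopropyl]-2,3,6,7-tetrahydrooxepin-2-yl]-6-[(triethylsilyl)oxy]hex-3-en-1-yn-1-yl}tri(propan-2-yl)silane, via lithiated bis-silylpropyne 31 (not isolated)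
Conditions: 30, n-BuLi, THF, −20 °C; then 27, −78 °C
Reagents that add atoms: none
Why: In this Peterson olefination the lithiated reagent adds to the aldehyde and silanolate is lost spontaneously to form C3=C4, and the two bulky TIPS groups steer the addition towards the adduct that gives the Z enyne.

**Step 20**
Reactants: 32 {(3Z,6S)-6-[(2S,7R)-7-[(1S)-1-bromopropyl]-2,3,6,7-tetrahydrooxepin-2-yl]-6-[(triethylsilyl)oxy]hex-3-en-1-yn-1-yl}tri(propan-2-yl)silane
Product: 33 (1S,3Z)-1-[(2S,7R)-7-[(1S)-1-bromopropyl]-2,3,6,7-tetrahydrooxepin-2-yl]hex-3-en-5-yn-1-ol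
Conditions: TBAF, AcOH (1:1), THF, 0 °C → rt
Reagents that add atoms: none
Why: Fluoride-mediated desilylation cleaves both the O–TES and the alkynyl C–TIPS bond, and the acetic acid buffer keeps O6 protonated so that it does not displace the C13 bromide.

**Step 21**
Reactants: 33 (1S,3Z)-1-[(2S,7R)-7-[(1S)-1-bromopropyl]-2,3,6,7-tetrahydrooxepin-2-yl]hex-3-en-5-yn-1-ol
Product: 34 (1S,3Z)-1-[(2S,7R)-7-[(1S)-1-bromopropyl]-2,3,6,7-tetrahydrooxepin-2-yl]hex-3-en-5-yn-1-yl acetate
Conditions: Ac2O, pyridine, DMAP (cat.), CH2Cl2, 0 °C → rt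
Reagents that add atoms: acetic anhydride, CC(=O)OC(C)=O
Why: DMAP-catalysed O-acylation of the secondary alcohol leaves the C6–O bond intact and completes the target.

**Compound list**

1 | [(4S,5S)-2,2-dimethyl-1,3-dioxolane-4,5-diyl]bis(methylene) bis(4-methylbenzenesulfonate) | Cc1ccc(cc1)S(=O)(=O)OC[C@@H]1OC(C)(C)O[C@H]1COS(=O)(=O)c1ccc(C)cc1 | starting material
2 | (2S,3S)-2,3-dihydroxybutane-1,4-diyl bis(4-methylbenzenesulfonate) | Cc1ccc(cc1)S(=O)(=O)OC[C@H](O)[C@@H](O)COS(=O)(=O)c1ccc(C)cc1 | intermediate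
3 | (2S,2'S)-2,2'-bioxirane | C1O[C@@H]1[C@@H]1CO1 | intermediate
4 | (chloromethyl)dimethyl(propan-2-yloxy)silane | CC(C)O[Si](C)(C)CCl | starting material
5 | {[dimethyl(propan-2-yloxy)silyl]methyl}magnesium chloride | CC(C)O[Si](C)(C)C[Mg]Cl | intermediate
6 | (1S)-3-[dimethyl(propan-2-yloxy)silyl]-1-[(2S)-oxiran-2-yl]propan-1-ol | CC(C)O[Si](C)(C)CC[C@H](O)[C@@H]1CO1 | intermediate
7 | (1S)-1-[(2S)-oxiran-2-yl]propane-1,3-diol | OCC[C@H](O)[C@@H]1CO1 | intermediate
8 | (4S)-2,2-dimethyl-4-[(2S)-oxiran-2-yl]-1,3-dioxane | CC1(C)OCC[C@@H]([C@@H]2CO2)O1 | intermediate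
9 | tert-butyldimethyl(prop-2-yn-1-yloxy)silane | C#CCO[Si](C)(C)C(C)(C)C | starting material
10 | lithium 3-[(tert-butyldimethylsilyl)oxy]prop-1-yn-1-ide | [Li]C#CCO[Si](C)(C)C(C)(C)C | intermediate
11 | (1S)-5-[(tert-butyldimethylsilyl)oxy]-1-[(4S)-2,2-dimethyl-1,3-dioxan-4-yl]pent-3-yn-1-ol | CC1(C)OCC[C@@H]([C@@H](O)CC#CCO[Si](C)(C)C(C)(C)C)O1 | intermediate
12 | 2-chloro-N,N-dimethylacetamide | CN(C)C(=O)CCl | starting material
13 | sodium alkoxide of 11 | [Na+].CC1(C)OCC[C@@H]([C@@H]([O-])CC#CCO[Si](C)(C)C(C)(C)C)O1 | intermediate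
14 | 2-{[(1S)-5-[(tert-butyldimethylsilyl)oxy]-1-[(4S)-2,2-dimethyl-1,3-dioxan-4-yl]pent-3-yn-1-yl]oxy}-N,N-dimethylacetamide | CN(C)C(=O)CO[C@@H](CC#CCO[Si](C)(C)C(C)(C)C)[C@@H]1CCOC(C)(C)O1 | intermediate
15 | 2-{[(1S)-1-[(4S)-2,2-dimethyl-1,3-dioxan-4-yl]-5-hydroxypent-3-yn-1-yl]oxy}-N,N-dimethylacetamide | CN(C)C(=O)CO[C@@H](CC#CCO)[C@@H]1CCOC(C)(C)O1 | intermediate
16 | 2-{[(1S,3Z)-1-[(4S)-2,2-dimethyl-1,3-dioxan-4-yl]-5-hydroxypent-3-en-1-yl]oxy}-N,N-dimethylacetamide | CN(C)C(=O)CO[C@@H](C/C=C\CO)[C@@H]1CCOC(C)(C)O1 | intermediate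
17 | (2Z,5S)-5-[2-(dimethylamino)-2-oxoethoxy]-5-[(4S)-2,2-dimethyl-1,3-dioxan-4-yl]pent-2-en-1-yl methanesulfonate | CN(C)C(=O)CO[C@@H](C/C=C\COS(C)(=O)=O)[C@@H]1CCOC(C)(C)O1 | intermediate
18 | 2-{[(1S,3Z)-5-chloro-1-[(4S)-2,2-dimethyl-1,3-dioxan-4-yl]pent-3-en-1-yl]oxy}-N,N-dimethylacetamide | CN(C)C(=O)CO[C@@H](C/C=C\CCl)[C@@H]1CCOC(C)(C)O1 | intermediate
19 | potassium (Z)-enolate of 18 | [K+].CN(C)/C([O-])=C/O[C@@H](C/C=C\CCl)[C@@H]1CCOC(C)(C)O1 | intermediate
20 | (2R,7S)-7-[(4S)-2,2-dimethyl-1,3-dioxan-4-yl]-N,N-dimethyl-2,3,6,7-tetrahydrooxepine-2-carboxamide | CC1(C)OCC[C@@H]([C@@H]2CC=CC[C@H](C(=O)N(C)C)O2)O1 | intermediate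
21 | bromomagnesium hemiaminal from 20 and EtMgBr (hemiaminal carbon undefined) | CC1(C)OCC[C@@H]([C@@H]2CC=CC[C@H](C(CC)(O[Mg]Br)N(C)C)O2)O1 | intermediate
22 | 1-[(2R,7S)-7-[(4S)-2,2-dimethyl-1,3-dioxan-4-yl]-2,3,6,7-tetrahydrooxepin-2-yl]propan-1-one | CC1(C)OCC[C@@H]([C@@H]2CC=CC[C@H](C(=O)CC)O2)O1 | intermediate
23 | (1R)-1-[(2R,7S)-7-[(4S)-2,2-dimethyl-1,3-dioxan-4-yl]-2,3,6,7-tetrahydrooxepin-2-yl]propan-1-ol | CC1(C)OCC[C@@H]([C@@H]2CC=CC[C@H]([C@H](O)CC)O2)O1 | intermediate
24 | (4S)-4-[(2S,7R)-7-[(1S)-1-bromopropyl]-2,3,6,7-tetrahydrooxepin-2-yl]-2,2-dimethyl-1,3-dioxane | CC1(C)OCC[C@@H]([C@@H]2CC=CC[C@H]([C@@H](Br)CC)O2)O1 | intermediate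
25 | (1S)-1-[(2S,7R)-7-[(1S)-1-bromopropyl]-2,3,6,7-tetrahydrooxepin-2-yl]propane-1,3-diol | OCC[C@H](O)[C@@H]1CC=CC[C@H]([C@@H](Br)CC)O1 | intermediate
26 | (2S,7R)-2-[(1S)-1,3-bis(triethylsilyloxy)propyl]-7-[(1S)-1-bromopropyl]-2,3,6,7-tetrahydrooxepine | CC[Si](CC)(CC)OCC[C@H](O[Si](CC)(CC)CC)[C@@H]1CC=CC[C@H]([C@@H](Br)CC)O1 | intermediate
27 | (3S)-3-[(2S,7R)-7-[(1S)-1-bromopropyl]-2,3,6,7-tetrahydrooxepin-2-yl]-3-[(triethylsilyl)oxy]propanal | O=CC[C@H](O[Si](CC)(CC)CC)[C@@H]1CC=CC[C@H]([C@@H](Br)CC)O1 | intermediate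
28 | tri(propan-2-yl)(prop-1-yn-1-yl)silane | CC#C[Si](C(C)C)(C(C)C)C(C)C | starting material
29 | [3-(triisopropylsilyl)prop-2-yn-1-yl]lithium | [Li]CC#C[Si](C(C)C)(C(C)C)C(C)C | intermediate
30 | 1,3-bis(triisopropylsilyl)prop-1-yne | CC(C)[Si](CC#C[Si](C(C)C)(C(C)C)C(C)C)(C(C)C)C(C)C | intermediate
31 | [1,3-bis(triisopropylsilyl)prop-2-yn-1-yl]lithium | [Li]C(C#C[Si](C(C)C)(C(C)C)C(C)C)[Si](C(C)C)(C(C)C)C(C)C | intermediate
32 | {(3Z,6S)-6-[(2S,7R)-7-[(1S)-1-bromopropyl]-2,3,6,7-tetrahydrooxepin-2-yl]-6-[(triethylsilyl)oxy]hex-3-en-1-yn-1-yl}tri(propan-2-yl)silane | CC(C)[Si](C#C/C=C\C[C@H](O[Si](CC)(CC)CC)[C@@H]1CC=CC[C@H]([C@@H](Br)CC)O1)(C(C)C)C(C)C | intermediate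
33 | (1S,3Z)-1-[(2S,7R)-7-[(1S)-1-bromopropyl]-2,3,6,7-tetrahydrooxepin-2-yl]hex-3-en-5-yn-1-ol | C#C/C=C\C[C@H](O)[C@@H]1CC=CC[C@H]([C@@H](Br)CC)O1 | intermediate
34 | (1S,3Z)-1-[(2S,7R)-7-[(1S)-1-bromopropyl]-2,3,6,7-tetrahydrooxepin-2-yl]hex-3-en-5-yn-1-yl acetate | C#C/C=C\C[C@H](OC(C)=O)[C@@H]1CC=CC[C@H]([C@@H](Br)CC)O1 | target

**Step count**

- Total step count: 21.
- Longest linear sequence: 20 steps (1 to 34 through steps 1–17 and 19–21). Step 18 is a one-step side branch.

**The three steps most likely to fail**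

**Step 3, mono-opening of the diepoxide.** The bulky silylmethyl copper species may transfer slowly. A second opening, and migration of the remaining epoxide through the neighbouring magnesium alkoxide, could then compete.

The fallback replaces the C1 synthon by a faster-reacting C2 synthon whose extra carbon is later excised. It sets out from 3. Vinylmagnesium bromide with catalytic CuI in THF at −40 °C should give (1S)-1-[(2S)-oxiran-2-yl]but-3-en-1-ol F1. Ozonolysis in CH2Cl2/MeOH at −78 °C then leads to (3S)-3-hydroxy-3-[(2S)-oxiran-2-yl]propanal F2. This aldehyde is reduced in the same flask with NaBH4, and the route is rejoined at 7.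

**Step 11, ring closure.** The closure may leak into SN2′ attack at C9 or into intermolecular alkylation, or the cis preference at C12 may erode.

In the fallback the C11–C12 bond is still made by enolate allylation, but intermolecularly under auxiliary control, and the ring is closed at the olefin instead. It sets out from 8.
- Copper-catalysed opening with vinylmagnesium bromide gives (1S)-1-[(4S)-2,2-dimethyl-1,3-dioxan-4-yl]but-3-en-1-ol F3.
- NaH and bromoacetic acid in THF give {[(1S)-1-[(4S)-2,2-dimethyl-1,3-dioxan-4-yl]but-3-en-1-yl]oxy}acetic acid F4.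
- Pivaloyl chloride and Et3N convert this acid into its mixed pivalic anhydride F5.
- The anhydride acylates lithiated (4S)-4-benzyl-1,3-oxazolidin-2-one to give the N-glycolyl imide (4S)-4-benzyl-3-({[(1S)-1-[(4S)-2,2-dimethyl-1,3-dioxan-4-yl]but-3-en-1-yl]oxy}acetyl)-1,3-oxazolidin-2-one F6.
- NaHMDS and allyl iodide at −78 °C (oxazolidinone glycolate alkylation, with the electrophile approaching anti to the benzyl group) set 12R in the (2R)-pent-4-enoyl imide F7.
- Ring-closing metathesis with the second-generation Grubbs catalyst in CH2Cl2 at 40 °C forms C9=C10 in the oxepene imide F8.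
- Aminolysis with Me2NH·HCl/AlMe3 rejoins the route at 20.

**Step 14, bromination.** At 70 °C, participation of the ring oxygen (loss of clean inversion, skeletal rearrangement) and E2 elimination may compete with the direct displacement.

The fallback separates activation from displacement, so that the substitution can run at lower temperature with a soluble bromide. It sets out from 23. Chloromethanesulfonyl chloride and 2,6-lutidine in CH2Cl2 at 0 °C give the isolable (1R)-chloromethanesulfonate F9. LiBr in THF at 40 °C then displaces this sulfonate with inversion, and the route is rejoined at 24.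

**Further compounds**

F1 | step 3 | (1S)-1-[(2S)-oxiran-2-yl]but-3-en-1-ol | C=CC[C@H](O)[C@@H]1CO1
F2 | step 3 | (3S)-3-hydroxy-3-[(2S)-oxiran-2-yl]propanal | O=CC[C@H](O)[C@@H]1CO1
F3 | step 11 | (1S)-1-[(4S)-2,2-dimethyl-1,3-dioxan-4-yl]but-3-en-1-ol | CC1(C)OCC[C@@H]([C@@H](O)CC=C)O1
F4 | step 11 | {[(1S)-1-[(4S)-2,2-dimethyl-1,3-dioxan-4-yl]but-3-en-1-yl]oxy}acetic acid | OC(=O)CO[C@@H](CC=C)[C@@H]1CCOC(C)(C)O1
F5 | step 11 | {[(1S)-1-[(4S)-2,2-dimethyl-1,3-dioxan-4-yl]but-3-en-1-yl]oxy}acetic 2,2-dimethylpropanoic anhydride | CC(C)(C)C(=O)OC(=O)CO[C@@H](CC=C)[C@@H]1CCOC(C)(C)O1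
F6 | step 11 | (4S)-4-benzyl-3-({[(1S)-1-[(4S)-2,2-dimethyl-1,3-dioxan-4-yl]but-3-en-1-yl]oxy}acetyl)-1,3-oxazolidin-2-one | O=C(CO[C@@H](CC=C)[C@@H]1CCOC(C)(C)O1)N1[C@@H](Cc2ccccc2)COC1=O
F7 | step 11 | (4S)-4-benzyl-3-[(2R)-2-{[(1S)-1-[(4S)-2,2-dimethyl-1,3-dioxan-4-yl]but-3-en-1-yl]oxy}pent-4-enoyl]-1,3-oxazolidin-2-one | O=C([C@@H](CC=C)O[C@@H](CC=C)[C@@H]1CCOC(C)(C)O1)N1[C@@H](Cc2ccccc2)COC1=O
F8 | step 11 | (4S)-4-benzyl-3-{[(2R,7S)-7-[(4S)-2,2-dimethyl-1,3-dioxan-4-yl]-2,3,6,7-tetrahydrooxepin-2-yl]carbonyl}-1,3-oxazolidin-2-one | O=C([C@H]1CC=CC[C@@H]([C@@H]2CCOC(C)(C)O2)O1)N1[C@@H](Cc2ccccc2)COC1=O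
F9 | step 14 | (1R)-1-[(2R,7S)-7-[(4S)-2,2-dimethyl-1,3-dioxan-4-yl]-2,3,6,7-tetrahydrooxepin-2-yl]propyl chloromethanesulfonate | CC1(C)OCC[C@@H]([C@@H]2CC=CC[C@H]([C@H](OS(=O)(=O)CCl)CC)O2)O1
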